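The route rests on cutting C7–C8 of the ten-membered carbocycle (C1–C10). The feature used is that C8, the ester-bearing carbinol carbon, is bonded to C7, the β-carbon of the C12 carbonyl in the five-membered lactone ring, so a ketyl at C8 can add to a butenolide. In one operation, samarium diiodide should form C7–C8, close the ten-membered ring and set C7 and C8 from the single stereocentre C6. The substrate is an open-chain dienal (Z-C4=C5, E-C1=C10, C8 aldehyde) carrying the C6-butenolide, built by a B-alkyl Suzuki coupling and an asymmetric propiolate addition. Acylation, α-methylenation and C1=C10 epoxidation then finish the target.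

Key step: step 9

Atom numbers are germacrane numbers: ring C1–C10, lactone carbons C11–C13, C14 on C10, C15 on C4.
Assumption: the zinc–ProPhenol alkynylation is taken to give the (4R)-carbinol 13 with the (S,S)-ligand; if the catalyst delivers the antipode, the (R,R)-ligand is used with no other change.

Step 1
Reactants: 1 tert-butyl(but-3-yn-1-yloxy)dimethylsilane; 2 vinyl bromide
Product: 4 tert-butyldimethyl{[(3E)-3-methylhexa-3,5-dien-1-yl]oxy}silane, via alkenylalane 3 (not isolated)
Conditions: AlMe3, Cp2ZrCl2 (25 mol%), CH2Cl2, 0 °C to rt; then 2, ZnCl2, Pd(PPh3)4 (5 mol%), THF, rt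
Reagents that add atoms: trimethylaluminium, C[Al](C)C
Why: Zirconium-catalysed Negishi carboalumination adds methyl and aluminium syn across the terminal alkyne (aluminium at the terminus), which fixes the E geometry of C1=C10 with C14; the alkenylalane is then vinylated by palladium-catalysed Negishi cross-coupling with retention.

Step 2
Reactants: 5 but-2-yn-1-ol
Product: 7 (2Z)-3-iodobut-2-en-1-ol, via oxaaluminacycle 6 (not isolated)
Conditions: NaAlH2(OCH2CH2OMe)2 (Red-Al), THF, 0 °C to rt; then I2, THF, −78 °C to 0 °C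
Reagents that add atoms: iodine, II
Why: Hydroxyl-directed trans-hydroalumination of the propargylic alcohol places aluminium on C3 cis to the carbinol carbon in a five-membered aluminate, and iodinolysis with retention gives the Z-iodide that later fixes the C4=C5 geometry.

Step 3
Reactants: 4 tert-butyldimethyl{[(3E)-3-methylhexa-3,5-dien-1-yl]oxy}silane; 7 (2Z)-3-iodobut-2-en-1-ol
Product: 9 (2Z,6E)-9-{[tert-butyl(dimethyl)silyl]oxy}-3,7-dimethylnona-2,6-dien-1-ol, via alkylborane 8 (not isolated)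
Conditions: 9-BBN, THF, 0 °C to rt; then 7, PdCl2(dppf) (5 mol%), AsPh3, Cs2CO3, DMF/H2O, rt
Reagents that add atoms: none
Why: 9-BBN hydroborates only the terminal monosubstituted alkene of the diene at its CH2 end, and the B-alkyl Suzuki–Miyaura coupling joins C3 to C4 with retention of the Z-iodide geometry while tolerating the free allylic alcohol.

Step 4
Reactants: 9 (2Z,6E)-9-{[tert-butyl(dimethyl)silyl]oxy}-3,7-dimethylnona-2,6-dien-1-ol
Product: 10 (2Z,6E)-9-{[tert-butyl(dimethyl)silyl]oxy}-3,7-dimethylnona-2,6-dienal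
Conditions: MnO2, CH2Cl2, rt
Reagents that add atoms: none
Why: Allylic oxidation with activated MnO2 under neutral conditions, the standard way to convert nerol-type Z-allylic alcohols to Z-enals without Z-to-E isomerisation; the enal is used at once.

Step 5
Reactants: 10 (2Z,6E)-9-{[tert-butyl(dimethyl)silyl]oxy}-3,7-dimethylnona-2,6-dienal; 11 methyl propiolate
Product: 13 methyl (4R,5Z,9E)-12-{[tert-butyl(dimethyl)silyl]oxy}-4-hydroxy-6,10-dimethyldodeca-5,9-dien-2-ynoate, via alkynylzinc 12 (not isolated)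
Conditions: 11 (3 equiv), Me2Zn (3 equiv), (S,S)-ProPhenol (10 mol%), Ph3P=O (20 mol%), toluene, 0 °C; then 10
Reagents that add atoms: none
Why: Dinuclear zinc–ProPhenol asymmetric alkynylation of an α,β-unsaturated aldehyde: the chiral catalyst delivers the alkynylzinc to one carbonyl face in a 1,2-addition and so sets C6 (4R in 13, the spatial arrangement of C6 in the target).

Step 6
Reactants: 13 methyl (4R,5Z,9E)-12-{[tert-butyl(dimethyl)silyl]oxy}-4-hydroxy-6,10-dimethyldodeca-5,9-dien-2-ynoate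
Product: 15 (5S)-5-[(1Z,5E)-8-{[tert-butyl(dimethyl)silyl]oxy}-2,6-dimethylocta-1,5-dien-1-yl]furan-2(5H)-one, via hydroxy enoate 14 (not isolated)
Conditions: H2 (1 atm), Pd/CaCO3 poisoned with Pb(OAc)2 (Lindlar catalyst), quinoline, EtOAc, rt; then PPTS (cat.), CH2Cl2, rt
Reagents that add atoms: none
Why: Lindlar semihydrogenation of the ynoate gives the Z-γ-hydroxy enoate, which lactonises to the butenolide; the trisubstituted alkenes are not reduced and C6 is untouched (its label changes from R to S through CIP priorities only).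

Step 7
Reactants: 15 (5S)-5-[(1Z,5E)-8-{[tert-butyl(dimethyl)silyl]oxy}-2,6-dimethylocta-1,5-dien-1-yl]furan-2(5H)-one
Product: 16 (5S)-5-[(1Z,5E)-8-hydroxy-2,6-dimethylocta-1,5-dien-1-yl]furan-2(5H)-one
Conditions: HF·pyridine, pyridine, THF, 0 °C to rt
Reagents that add atoms: none
Why: Fluoride cleavage of the primary silyl ether under buffered, weakly acidic conditions; basic fluoride is avoided because γ-deprotonation of the butenolide would racemise C6 or move C4=C5 into conjugation.

Step 8
Reactants: 16 (5S)-5-[(1Z,5E)-8-hydroxy-2,6-dimethylocta-1,5-dien-1-yl]furan-2(5H)-one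
Product: 17 (3E,7Z)-3,7-dimethyl-8-[(2S)-5-oxo-2,5-dihydrofuran-2-yl]octa-3,7-dienal
Conditions: Dess–Martin periodinane, NaHCO3, CH2Cl2, 0 °C
Reagents that add atoms: none
Why: Dess–Martin oxidation of the primary alcohol under buffered neutral conditions should give the β,γ-unsaturated C8 aldehyde without moving C1=C10 into conjugation; the aldehyde is used immediately.

Step 9
Reactants: 17 (3E,7Z)-3,7-dimethyl-8-[(2S)-5-oxo-2,5-dihydrofuran-2-yl]octa-3,7-dienal
Product: 18 (3aR,4R,6E,10Z,11aR)-4-hydroxy-6,10-dimethyl-3a,4,5,8,9,11a-hexahydrocyclodeca[b]furan-2(3H)-one (8β-hydroxygermacra-1(10)E,4Z-dien-6α,12-olide without C13; 6R,7R,8R)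
Conditions: SmI2 (3 equiv), t-BuOH (3 equiv), THF, slow addition of 17 (final 0.002 M), −78 °C to −20 °C; pH 7 buffer work-up
Reagents that add atoms: none
Why: Proposed new method: SmI2 reduces the C8 aldehyde to a samarium ketyl radical that adds to C7, the β-carbon of the butenolide, in a 10-exo-trig closure of the carbocycle, and a second electron gives the C11 samarium enolate, which t-BuOH protonates to the saturated lactone. The closest known reaction type is the SmI2 ketyl–enoate reductive cyclisation, established for five- to eight-membered rings, together with intermolecular ketyl additions to butenolides, so closure at ten-ring size is the untested element. The ring is expected to close because the Z-C4=C5 and E-C1=C10 bonds leave few rotors in the tether, the butenolide is an activated, polarity-matched acceptor, and high dilution with slow addition suppresses pinacol dimerisation. C7 is controlled by the C6 stereocentre: the bond must form on the butenolide face anti to C5, which gives the trans-fused lactone with C5 and C8 trans on the new ring. C8 is controlled by the transition-state geometry, samarium bridging the ketyl oxygen and the lactone carbonyl so that O8 ends cis to C11 (8β, 8R). The selectivity needed is therefore anti-to-C5 face selectivity plus the 8β carbinol, secured by the C6 substituent, the two alkene geometries of the tether and the samarium chelate.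

Step 10
Reactants: 19 angelic acid
Product: 20 (2Z)-2-methylbut-2-en-1-ol
Conditions: LiAlH4, Et2O, 0 °C to rt
Reagents that add atoms: none
Why: Hydride reduction of the carboxylic acid to the allylic alcohol; the trisubstituted Z-alkene is neither reduced nor isomerised.

Step 11
Reactants: 20 (2Z)-2-methylbut-2-en-1-ol
Product: 21 [(2R,3S)-2,3-dimethyloxiran-2-yl]methanol
Conditions: Ti(OiPr)4 (10 mol%), D-(−)-diethyl tartrate (12 mol%), t-BuOOH, 4 Å MS, CH2Cl2, −20 °C
Reagents that add atoms: tert-butyl hydroperoxide, CC(C)(C)OO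
Why: Sharpless asymmetric epoxidation: the D-(−)-tartrate catalyst delivers oxygen to the alkene face that gives the (2R,3S)-epoxy alcohol, and the Z-alkene fixes the cis relation of the C3 methyl and CH2OH.

Step 12
Reactants: 21 [(2R,3S)-2,3-dimethyloxiran-2-yl]methanol
Product: 22 (2S,3S)-2,3-dimethyloxirane-2-carboxylic acid
Conditions: RuCl3 (cat.), NaIO4, MeCN/EtOAc/H2O, rt
Reagents that add atoms: water, O
Why: Ruthenium tetroxide oxidation (Sharpless conditions) of the primary alcohol to the acid leaves the epoxide intact; the C2 label changes from R to S by CIP priority only.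

Step 13
Reactants: 18 (3aR,4R,6E,10Z,11aR)-4-hydroxy-6,10-dimethyl-3a,4,5,8,9,11a-hexahydrocyclodeca[b]furan-2(3H)-one; 22 (2S,3S)-2,3-dimethyloxirane-2-carboxylic acid
Product: 24 (3aR,4R,6E,10Z,11aR)-6,10-dimethyl-2-oxo-2,3,3a,4,5,8,9,11a-octahydrocyclodeca[b]furan-4-yl (2S,3S)-2,3-dimethyloxirane-2-carboxylate, via mixed anhydride 23 (not isolated)
Conditions: 22, 2,4,6-trichlorobenzoyl chloride, Et3N, toluene, rt; then 18, DMAP, toluene, rt
Reagents that add atoms: none
Why: Yamaguchi esterification acylates the hindered 8β-hydroxyl through the acylpyridinium ion; the acid has no α-hydrogen to epimerise, and no alkoxide is formed that could translactonise O8 onto C12.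

Step 14
Reactants: 24 (3aR,4R,6E,10Z,11aR)-6,10-dimethyl-2-oxo-2,3,3a,4,5,8,9,11a-octahydrocyclodeca[b]furan-4-yl (2S,3S)-2,3-dimethyloxirane-2-carboxylate
Product: 28 (3aR,4R,6E,10Z,11aR)-6,10-dimethyl-3-methylidene-2-oxo-2,3,3a,4,5,8,9,11a-octahydrocyclodeca[b]furan-4-yl (2S,3S)-2,3-dimethyloxirane-2-carboxylate, via lithium enolate 25 (not isolated), via Mannich base 26 (not isolated), via methiodide 27 (not isolated)
Conditions: LiN(iPr)2, THF, −78 °C; CH2=NMe2+ I−, −78 to 0 °C; MeI, MeOH, rt; NaHCO3 (aq), CH2Cl2, rt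
Reagents that add atoms: N,N-dimethylmethyleneiminium iodide (Eschenmoser's salt), C=[N+](C)C.[I-]
Why: Kinetic deprotonation at C11, Mannich reaction with Eschenmoser's salt, quaternisation and Hofmann-type elimination install the C11=C13 methylene; the O8 ester has no α-hydrogen and a quaternary α-carbon, so it should survive the short exposure to the enolate at −78 °C.

Step 15
Reactants: 28 (3aR,4R,6E,10Z,11aR)-6,10-dimethyl-3-methylidene-2-oxo-2,3,3a,4,5,8,9,11a-octahydrocyclodeca[b]furan-4-yl (2S,3S)-2,3-dimethyloxirane-2-carboxylate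
Product: 29 (1R,4Z,6R,7R,8R,10R)-1,10-epoxy-8-{[(2S,3S)-2,3-dimethyloxirane-2-carbonyl]oxy}germacra-4,11(13)-dien-12,6-olide (target CNP0165580.1)
Conditions: mCPBA, NaHCO3, CH2Cl2, 0 °C
Reagents that add atoms: 3-chloroperoxybenzoic acid, O=C(OO)c1cccc(Cl)c1
Why: Prilezhaev epoxidation: the peracid takes the most electron-rich alkene, C1=C10 (C4=C5 is deactivated by the allylic lactone oxygen, C11=C13 is electron-poor), on its exposed outer face in the ring conformer with C14 on the β side, which should give the trans (1R,10R) epoxide as in peracid epoxidations of related germacranolides.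

Compound list
1 | tert-butyl(but-3-yn-1-yloxy)dimethylsilane | C#CCCO[Si](C)(C)C(C)(C)C | starting material
2 | vinyl bromide | C=CBr | starting material
3 | {(1E)-4-{[tert-butyl(dimethyl)silyl]oxy}-2-methylbut-1-en-1-yl}(dimethyl)alane | C[Al](C)/C=C(\C)CCO[Si](C)(C)C(C)(C)C | intermediate
4 | tert-butyldimethyl{[(3E)-3-methylhexa-3,5-dien-1-yl]oxy}silane | C=C/C=C(\C)CCO[Si](C)(C)C(C)(C)C | intermediate
5 | but-2-yn-1-ol | CC#CCO | starting material
6 | sodium 2,2-bis(2-methoxyethoxy)-3-methyl-2,5-dihydro-1,2-oxaaluminol-2-uide (aluminium bonded to O1 and C3 of the butenol) | CC1=CCO[Al-]1(OCCOC)OCCOC.[Na+] | intermediate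
7 | (2Z)-3-iodobut-2-en-1-ol | OC/C=C(/C)I | intermediate
8 | 9-[(3E)-6-{[tert-butyl(dimethyl)silyl]oxy}-4-methylhex-3-en-1-yl]-9-borabicyclo[3.3.1]nonane | CC(C)(C)[Si](C)(C)OCC/C(C)=C/CCB1C2CCCC1CCC2 | intermediate
9 | (2Z,6E)-9-{[tert-butyl(dimethyl)silyl]oxy}-3,7-dimethylnona-2,6-dien-1-ol | OC/C=C(/C)CC/C=C(\C)CCO[Si](C)(C)C(C)(C)C | intermediate
10 | (2Z,6E)-9-{[tert-butyl(dimethyl)silyl]oxy}-3,7-dimethylnona-2,6-dienal | O=C/C=C(/C)CC/C=C(\C)CCO[Si](C)(C)C(C)(C)C | intermediate
11 | methyl propiolate | C#CC(=O)OC | starting material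
12 | methyl 3-(methylzincio)prop-2-ynoate | C[Zn]C#CC(=O)OC | intermediate
13 | methyl (4R,5Z,9E)-12-{[tert-butyl(dimethyl)silyl]oxy}-4-hydroxy-6,10-dimethyldodeca-5,9-dien-2-ynoate | O[C@@H](C#CC(=O)OC)/C=C(/C)CC/C=C(\C)CCO[Si](C)(C)C(C)(C)C | intermediate
14 | methyl (2Z,4S,5Z,9E)-12-{[tert-butyl(dimethyl)silyl]oxy}-4-hydroxy-6,10-dimethyldodeca-2,5,9-trienoate | COC(=O)/C=C\[C@H](O)/C=C(/C)CC/C=C(\C)CCO[Si](C)(C)C(C)(C)C | intermediate
15 | (5S)-5-[(1Z,5E)-8-{[tert-butyl(dimethyl)silyl]oxy}-2,6-dimethylocta-1,5-dien-1-yl]furan-2(5H)-one | O=C1O[C@@H](C=C1)/C=C(/C)CC/C=C(\C)CCO[Si](C)(C)C(C)(C)C | intermediate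
16 | (5S)-5-[(1Z,5E)-8-hydroxy-2,6-dimethylocta-1,5-dien-1-yl]furan-2(5H)-one | O=C1O[C@@H](C=C1)/C=C(/C)CC/C=C(\C)CCO | intermediate
17 | (3E,7Z)-3,7-dimethyl-8-[(2S)-5-oxo-2,5-dihydrofuran-2-yl]octa-3,7-dienal | O=C1O[C@@H](C=C1)/C=C(/C)CC/C=C(\C)CC=O | intermediate
18 | (3aR,4R,6E,10Z,11aR)-4-hydroxy-6,10-dimethyl-3a,4,5,8,9,11a-hexahydrocyclodeca[b]furan-2(3H)-one | C1C(=O)O[C@@H]2/C=C(/C)CC/C=C(\C)C[C@@H](O)[C@@H]12 | intermediate
19 | angelic acid, (2Z)-2-methylbut-2-enoic acid | C/C=C(/C)C(=O)O | starting material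
20 | (2Z)-2-methylbut-2-en-1-ol | C/C=C(/C)CO | intermediate
21 | [(2R,3S)-2,3-dimethyloxiran-2-yl]methanol | OC[C@@]1(C)O[C@H]1C | intermediate
22 | (2S,3S)-2,3-dimethyloxirane-2-carboxylic acid | OC(=O)[C@@]1(C)O[C@H]1C | intermediate
23 | (2S,3S)-2,3-dimethyloxirane-2-carboxylic 2,4,6-trichlorobenzoic anhydride | O=C(OC(=O)[C@@]1(C)O[C@H]1C)c1c(Cl)cc(Cl)cc1Cl | intermediate
24 | (3aR,4R,6E,10Z,11aR)-6,10-dimethyl-2-oxo-2,3,3a,4,5,8,9,11a-octahydrocyclodeca[b]furan-4-yl (2S,3S)-2,3-dimethyloxirane-2-carboxylate | C1C(=O)O[C@@H]2/C=C(/C)CC/C=C(\C)C[C@@H](OC(=O)[C@@]3(C)O[C@H]3C)[C@@H]12 | intermediate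
25 | lithium enolate of 24 (C11=C12–O−, lithium counter-ion) | C1=C([O-])O[C@@H]2/C=C(/C)CC/C=C(\C)C[C@@H](OC(=O)[C@@]3(C)O[C@H]3C)[C@@H]12.[Li+] | intermediate
26 | 11-(dimethylaminomethyl) derivative of 24 (Mannich base, C11 configuration not defined) | CN(C)CC1C(=O)O[C@@H]2/C=C(/C)CC/C=C(\C)C[C@@H](OC(=O)[C@@]3(C)O[C@H]3C)[C@@H]12 | intermediate
27 | 11-(trimethylammoniomethyl) derivative of 24, iodide (C11 configuration not defined) | C[N+](C)(C)CC1C(=O)O[C@@H]2/C=C(/C)CC/C=C(\C)C[C@@H](OC(=O)[C@@]3(C)O[C@H]3C)[C@@H]12.[I-] | intermediate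
28 | (3aR,4R,6E,10Z,11aR)-6,10-dimethyl-3-methylidene-2-oxo-2,3,3a,4,5,8,9,11a-octahydrocyclodeca[b]furan-4-yl (2S,3S)-2,3-dimethyloxirane-2-carboxylate | C=C1C(=O)O[C@@H]2/C=C(/C)CC/C=C(\C)C[C@@H](OC(=O)[C@@]3(C)O[C@H]3C)[C@@H]12 | intermediate
29 | (1R,4Z,6R,7R,8R,10R)-1,10-epoxy-8-{[(2S,3S)-2,3-dimethyloxirane-2-carbonyl]oxy}germacra-4,11(13)-dien-12,6-olide (1β,10α-epoxide, 8β-ester, 6α,12-lactone) | C=C1C(=O)O[C@@H]2/C=C(/C)CC[C@H]3O[C@]3(C)C[C@@H](OC(=O)[C@@]3(C)O[C@H]3C)[C@@H]12 | target

Total step count: 15.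
Longest linear sequence: 11 steps (1, 3, 4, 5, 6, 7, 8, 9, 13, 14, 15).

Steps most likely to fail

Step 9 (Proposed new method). The ten-membered transition state may not be reached, so that simple reduction of the aldehyde, pinacol dimerisation or reductive cleavage of the doubly allylic C6–O bond outruns cyclisation, or closure may occur on the butenolide face syn to C5.

Step 14. The C11 enolate may attack the neighbouring O8 ester carbonyl (acyl migration from oxygen to carbon), or enolisation may be incomplete. The fallback changes the order so that a silyl ether, not the final ester, is present during enolate chemistry; it sets out from 18 and returns at 28. Silylation (TESCl, imidazole, CH2Cl2) gives the triethylsilyl ether F1. LiN(iPr)2 gives its lithium enolate F2, Eschenmoser's salt the Mannich base F3, MeI the methiodide F4, and NaHCO3 the α-methylene silyl ether F5. HF·pyridine frees the hydroxy α-methylene lactone F6, and Yamaguchi acylation with 23 returns to 28.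

Step 15. Facial selectivity may be poor if the ring reacts through the conformer with C14 on the α side, and epoxidation of C4=C5 may compete. The fallback replaces substrate-controlled peracid attack by hydroxyl-directed epoxidation and moves it ahead of acylation; it sets out from 18 and returns at 29. VO(acac)2 (cat.) with t-BuOOH in CH2Cl2 at 0 °C should deliver oxygen from the vanadate ester of the 8β-hydroxyl to C1=C10 only, giving the epoxy alcohol F7. Yamaguchi acylation with 23 gives the epoxy ester F8. Methylenation as in step 14, through lithium enolate F9, Mannich base F10 and methiodide F11, gives 29.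

Further compounds
F1 | step 14 | triethylsilyl ether of 18 | C1C(=O)O[C@@H]2/C=C(/C)CC/C=C(\C)C[C@@H](O[Si](CC)(CC)CC)[C@@H]12
F2 | step 14 | lithium enolate of F1 | C1=C([O-])O[C@@H]2/C=C(/C)CC/C=C(\C)C[C@@H](O[Si](CC)(CC)CC)[C@@H]12.[Li+]
F3 | step 14 | 11-(dimethylaminomethyl) derivative of F1 | CN(C)CC1C(=O)O[C@@H]2/C=C(/C)CC/C=C(\C)C[C@@H](O[Si](CC)(CC)CC)[C@@H]12
F4 | step 14 | 11-(trimethylammoniomethyl) derivative of F1, iodide | C[N+](C)(C)CC1C(=O)O[C@@H]2/C=C(/C)CC/C=C(\C)C[C@@H](O[Si](CC)(CC)CC)[C@@H]12.[I-]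
F5 | step 14 | 3-methylidene derivative of F1 | C=C1C(=O)O[C@@H]2/C=C(/C)CC/C=C(\C)C[C@@H](O[Si](CC)(CC)CC)[C@@H]12
F6 | step 14 | (3aR,4R,6E,10Z,11aR)-4-hydroxy-6,10-dimethyl-3-methylidene-3a,4,5,8,9,11a-hexahydrocyclodeca[b]furan-2(3H)-one | C=C1C(=O)O[C@@H]2/C=C(/C)CC/C=C(\C)C[C@@H](O)[C@@H]12
F7 | step 15 | (1R,10R)-1,10-epoxide of 18 | C1C(=O)O[C@@H]2/C=C(/C)CC[C@H]3O[C@]3(C)C[C@@H](O)[C@@H]12
F8 | step 15 | (1R,10R)-1,10-epoxide of 24 | C1C(=O)O[C@@H]2/C=C(/C)CC[C@H]3O[C@]3(C)C[C@@H](OC(=O)[C@@]3(C)O[C@H]3C)[C@@H]12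
F9 | step 15 | lithium enolate of F8 | C1=C([O-])O[C@@H]2/C=C(/C)CC[C@H]3O[C@]3(C)C[C@@H](OC(=O)[C@@]3(C)O[C@H]3C)[C@@H]12.[Li+]
F10 | step 15 | 11-(dimethylaminomethyl) derivative of F8 | CN(C)CC1C(=O)O[C@@H]2/C=C(/C)CC[C@H]3O[C@]3(C)C[C@@H](OC(=O)[C@@]3(C)O[C@H]3C)[C@@H]12
F11 | step 15 | 11-(trimethylammoniomethyl) derivative of F8, iodide | C[N+](C)(C)CC1C(=O)O[C@@H]2/C=C(/C)CC[C@H]3O[C@]3(C)C[C@@H](OC(=O)[C@@]3(C)O[C@H]3C)[C@@H]12.[I-]
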